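**Retrosynthetic overview**

1. The target is epicatechin-(4β→6)-epiafzelechin-(4β→8)-epicatechin-(4β→6)-epicatechin (all units 2R,3R, all interflavan bonds 3,4-trans); the last operation is hydrogenolysis of its octadeca-O-benzyl ether.
2. Key disconnection: the pyran ring of the terminal (fourth) unit is cut at O1–C2 and C3–C4, giving an ortho-quinone methide (C4=C4a–C8a=O1) and a (Z)-2-arylvinylboronate for an oxa-[4+2]; C3–B then becomes C3–OH. This one operation sets C2 and C3 and brings in the catechol ring.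
3. Enabling feature: in that unit C4 is an unsubstituted CH2 ortho to the ring oxygen O1 on the phloroglucinol ring, and the interflavan carbon C6 is para to O1 and flanked by O5 and O7. The precursor is therefore a 4-(flavan-4-yl)-3,5-bis(benzyloxy)phenol whose two ortho carbons are equivalent and whose only free oxygen is O1, so the annulation can give only the 4→6-linked unit.
4. The trimer phenol comes from a 4β→8 Friedel–Crafts union of a dimeric C4 electrophile (epicatechin-(4β→6)-epiafzelechin) with C8 of one common block, penta-O-benzylepicatechin carrying a 2,6-bis(benzyloxy)-4-silyloxyphenyl group at C4β. The same block, desilylated, gives the dimer by the same annulation with a 4-benzyloxyphenyl dienophile.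
5. Ring order: the chroman rings of units one and three are bought as (−)-epicatechin, the pyran of the epiafzelechin unit is annulated next, and the pyran of the terminal epicatechin unit closes last.

Key step: step 17

Assumption: the sense of induction of the chiral acid in steps 9 and 17 cannot be predicted with certainty; which enantiomer to take is to be established by a model run on the saligenin from 3,5-bis(benzyloxy)phenol.

**Route**

Step 1
Reactants: 1 (−)-epicatechin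
Product: 2 5,7,3',4'-tetra-O-benzyl-(−)-epicatechin
Conditions: BnBr, K2CO3, DMF, 0 °C to rt
Reagents that add atoms: benzyl bromide BrCc1ccccc1
Why: Williamson etherification in which carbonate deprotonates only the four phenols, so the secondary 3-OH stays free and no stereocentre is touched.

Step 2
Reactants: 2 5,7,3',4'-tetra-O-benzyl-(−)-epicatechin
Product: 3 4β-(2-ethoxyethoxy)-5,7,3',4'-tetra-O-benzylepicatechin (4-alkoxy trans to 3-OH)
Conditions: DDQ, 2-ethoxyethanol, CH2Cl2, rt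
Reagents that add atoms: 2-ethoxyethanol CCOCCO
Why: DDQ benzylic oxidation (hydride abstraction from C4 to the A-ring-stabilised cation) with capture by the alcohol on the β-face, opposite the α-oriented 2-aryl and 3-OH groups; the new centre is only a leaving-group site.

Step 3
Reactants: 3 4β-(2-ethoxyethoxy)-5,7,3',4'-tetra-O-benzylepicatechin
Product: 4 3,5,7,3',4'-penta-O-benzyl-4β-(2-ethoxyethoxy)epicatechin
Conditions: NaH, BnBr, DMF, 0 °C to rt
Reagents that add atoms: benzyl bromide BrCc1ccccc1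
Why: Williamson O-benzylation of the secondary alkoxide, with the C4 ether stable to base; it removes the free hydroxyl that could O-alkylate in the later cationic couplings.

Step 4
Reactants: 5 3,5-bis(benzyloxy)phenol
Product: 6 [3,5-bis(benzyloxy)phenoxy]triisopropylsilane
Conditions: TIPSCl, imidazole, DMF, rt
Reagents that add atoms: chlorotriisopropylsilane CC(C)[Si](Cl)(C(C)C)C(C)C
Why: standard phenol silylation; the bulky silyl group marks the oxygen that will become O1 and shields both carbons ortho to it.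

Step 5
Reactants: 4 3,5,7,3',4'-penta-O-benzyl-4β-(2-ethoxyethoxy)epicatechin and 6 [3,5-bis(benzyloxy)phenoxy]triisopropylsilane
Product: 7 3,5,7,3',4'-penta-O-benzyl-4β-[2,6-bis(benzyloxy)-4-(triisopropylsilyloxy)phenyl]epicatechin (2,3-cis, 3,4-trans)
Conditions: 6 (3 equiv), TMSOTf (cat.), CH2Cl2, −78 to −40 °C; Et3N quench
Reagents that add atoms: none
Why: Lewis-acid Friedel–Crafts reaction of the flavan-4-yl cation, which is attacked on the β-face (anti to the 2-aryl and 3-OBn groups) to set C4, and by the arene carbon para to the silyloxy group because the triisopropylsilyl group blocks both ortho carbons.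

Step 6
Reactants: 7 3,5,7,3',4'-penta-O-benzyl-4β-[2,6-bis(benzyloxy)-4-(triisopropylsilyloxy)phenyl]epicatechin
Product: 8 3,5,7,3',4'-penta-O-benzyl-4β-[2,6-bis(benzyloxy)-4-hydroxyphenyl]epicatechin
Conditions: TBAF, THF, 0 °C
Reagents that add atoms: none
Why: fluoride cleavage of the aryl silyl ether frees the single phenol para to the interflavan carbon; benzyl ethers are inert.

Step 7
Reactants: 8 3,5,7,3',4'-penta-O-benzyl-4β-[2,6-bis(benzyloxy)-4-hydroxyphenyl]epicatechin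
Product: 10 3,5,7,3',4'-penta-O-benzyl-4β-[2,6-bis(benzyloxy)-4-hydroxy-3-(hydroxymethyl)phenyl]epicatechin, via salicylaldehyde 9 (not isolated)
Conditions: MgCl2, Et3N, (CH2O)n, THF, 65 °C; aqueous work-up; then NaBH4, THF/MeOH, 0 °C
Reagents that add atoms: formaldehyde (as paraformaldehyde) C=O
Why: magnesium-phenoxide-directed ortho-formylation (Casnati–Skattebøl) reacts only ortho to the one free phenol, whose two ortho carbons are equivalent, and stops at mono-formylation; borohydride then gives the saligenin, which is used without storage.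

Step 8
Reactants: 11 1-(benzyloxy)-4-ethynylbenzene
Product: 12 2-[(Z)-2-(4-benzyloxyphenyl)ethenyl]-4,4,5,5-tetramethyl-1,3,2-dioxaborolane
Conditions: HBpin, [Rh(cod)Cl]2 (cat.), P(iPr)3, Et3N, cyclohexane, rt
Reagents that add atoms: pinacolborane CC1(C)OBOC1(C)C
Why: rhodium-catalysed trans-hydroboration of a terminal alkyne through a metal vinylidene, which delivers the (Z)-1-alkenylboronate.

Step 9
Reactants: 10 3,5,7,3',4'-penta-O-benzyl-4β-[2,6-bis(benzyloxy)-4-hydroxy-3-(hydroxymethyl)phenyl]epicatechin and 12 2-[(Z)-2-(4-benzyloxyphenyl)ethenyl]-4,4,5,5-tetramethyl-1,3,2-dioxaborolane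
Product: 15 3,5,7,3',4'-penta-O-benzylepicatechin-(4β→6)-5,7,4'-tri-O-benzylepiafzelechin (new unit 2R,3R, its 3-OH free), via o-quinone methide 13 (not isolated), via 3-boryl flavan 14 (not isolated)
Conditions: 12 (3 equiv), 3,3'-bis(2,4,6-triisopropylphenyl)-H8-BINOL N-triflylphosphoramide (10 mol %) of the hand that gives the new (2R,3R) unit of 15, 5 Å MS, CH2Cl2, −20 °C, slow addition of 10; then NaBO3·4H2O, THF/H2O, rt
Reagents that add atoms: sodium perborate [Na+].[Na+].O[B-]1(O)OO[B-](O)(O)OO1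
Why: Proposed new method: the acid ionises the trioxygenated benzylic alcohol to the ion-paired o-quinone methide 13, which takes up the (Z)-alkenylboronate in an asynchronous, suprafacial oxa-[4+2] (closest known type: chiral Brønsted acid catalysed [4+2] of in situ o-quinone methides with styrenes); the Z geometry gives 2,3-cis, the chiral anion the (2R,3R) sense, the aryl- and β-C–B-stabilised charge at C2 the regiochemistry, and perborate oxidation with retention the 3-OH.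

Step 10
Reactants: 15 3,5,7,3',4'-penta-O-benzylepicatechin-(4β→6)-5,7,4'-tri-O-benzylepiafzelechin
Product: 16 3,5,7,3',4'-penta-O-benzylepicatechin-(4β→6)-[5,7,4'-tri-O-benzyl-4β-(2-ethoxyethoxy)epiafzelechin]
Conditions: DDQ, 2-ethoxyethanol, CH2Cl2, rt
Reagents that add atoms: 2-ethoxyethanol CCOCCO
Why: DDQ benzylic oxidation as in step 2; hydride should be taken from the open C4 methylene of the lower unit and not from the tertiary C4–H of the upper unit, which is buried between four ortho benzyloxy groups and the 3-OBn group.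

Step 11
Reactants: 16 3,5,7,3',4'-penta-O-benzylepicatechin-(4β→6)-[5,7,4'-tri-O-benzyl-4β-(2-ethoxyethoxy)epiafzelechin]
Product: 17 3,5,7,3',4'-penta-O-benzylepicatechin-(4β→6)-[3,5,7,4'-tetra-O-benzyl-4β-(2-ethoxyethoxy)epiafzelechin]
Conditions: NaH, BnBr, DMF, 0 °C to rt
Reagents that add atoms: benzyl bromide BrCc1ccccc1
Why: Williamson O-benzylation of the one free secondary hydroxyl, as in step 3.

Step 12
Reactants: 17 3,5,7,3',4'-penta-O-benzylepicatechin-(4β→6)-[3,5,7,4'-tetra-O-benzyl-4β-(2-ethoxyethoxy)epiafzelechin] and 7 3,5,7,3',4'-penta-O-benzyl-4β-[2,6-bis(benzyloxy)-4-(triisopropylsilyloxy)phenyl]epicatechin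
Product: 18 penta-O-benzylepicatechin-(4β→6)-tetra-O-benzylepiafzelechin-(4β→8)-{penta-O-benzyl-4β-[2,6-bis(benzyloxy)-4-(triisopropylsilyloxy)phenyl]epicatechin}
Conditions: 7 (3 equiv, excess to be recovered), TMSOTf (cat.), CH2Cl2, −78 to −40 °C; Et3N quench
Reagents that add atoms: none
Why: TMSOTf-mediated flavan-4-yl/arene condensation of the kind used for procyanidin oligomers; the cation is attacked on its β-face (3,4-trans) by C8 of 7, which is the least hindered nucleophilic carbon (C6 lies between two benzyloxy groups, the pendant arene is shielded by the silyl group), and the excess of 7 suppresses self-condensation.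

Step 13
Reactants: 18 the trimer silyl ether
Product: 19 penta-O-benzylepicatechin-(4β→6)-tetra-O-benzylepiafzelechin-(4β→8)-{penta-O-benzyl-4β-[2,6-bis(benzyloxy)-4-hydroxyphenyl]epicatechin}
Conditions: TBAF, THF, 0 °C
Reagents that add atoms: none
Why: fluoride desilylation frees the only phenol of the molecule, the future O1 of the terminal unit.

Step 14
Reactants: 19 the trimer phenol
Product: 21 penta-O-benzylepicatechin-(4β→6)-tetra-O-benzylepiafzelechin-(4β→8)-{penta-O-benzyl-4β-[2,6-bis(benzyloxy)-4-hydroxy-3-(hydroxymethyl)phenyl]epicatechin}, via salicylaldehyde 20 (not isolated)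
Conditions: MgCl2, Et3N, (CH2O)n, THF, 65 °C; aqueous work-up; then NaBH4, THF/MeOH, 0 °C
Reagents that add atoms: formaldehyde (as paraformaldehyde) C=O
Why: the same ortho-formylation/reduction as step 7; the basic, chelation-directed conditions leave the acid-labile interflavan bonds and the benzyloxyarenes alone.

Step 15
Reactants: 22 3,4-bis(benzyloxy)benzaldehyde
Product: 23 1,2-bis(benzyloxy)-4-ethynylbenzene
Conditions: dimethyl (1-diazo-2-oxopropyl)phosphonate, K2CO3, MeOH, rt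
Reagents that add atoms: Ohira–Bestmann reagent CC(=O)C(=[N+]=[N-])P(=O)(OC)OC
Why: Seyferth–Gilbert homologation in the Ohira–Bestmann form converts the aryl aldehyde into the terminal alkyne under mild base.

Step 16
Reactants: 23 1,2-bis(benzyloxy)-4-ethynylbenzene
Product: 24 2-[(Z)-2-(3,4-bis(benzyloxy)phenyl)ethenyl]-4,4,5,5-tetramethyl-1,3,2-dioxaborolane
Conditions: HBpin, [Rh(cod)Cl]2 (cat.), P(iPr)3, Et3N, cyclohexane, rt
Reagents that add atoms: pinacolborane CC1(C)OBOC1(C)C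
Why: rhodium-catalysed trans-hydroboration via a vinylidene, as in step 8, gives the (Z)-alkenylboronate.

Step 17
Reactants: 21 the trimer saligenin and 24 2-[(Z)-2-(3,4-bis(benzyloxy)phenyl)ethenyl]-4,4,5,5-tetramethyl-1,3,2-dioxaborolane
Product: 27 penta-O-benzylepicatechin-(4β→6)-tetra-O-benzylepiafzelechin-(4β→8)-penta-O-benzylepicatechin-(4β→6)-5,7,3',4'-tetra-O-benzylepicatechin (terminal unit 2R,3R, its 3-OH free), via o-quinone methide 25 (not isolated), via 3-boryl flavan 26 (not isolated)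
Conditions: 24 (3 equiv), 3,3'-bis(2,4,6-triisopropylphenyl)-H8-BINOL N-triflylphosphoramide (10 mol %) of the hand that gives the terminal (2R,3R) unit of 27, 5 Å MS, CH2Cl2, −20 °C, slow addition of 21; then NaBO3·4H2O, THF/H2O, rt
Reagents that add atoms: sodium perborate [Na+].[Na+].O[B-]1(O)OO[B-](O)(O)OO1
Why: Proposed new method: the chiral Brønsted acid ionises the 2,4,6-trioxygenated benzylic alcohol 21 to the ion-paired ortho-quinone methide 25, which undergoes an inverse-electron-demand oxa-[4+2] cycloaddition with the (Z)-alkenylboronate 24 in which the C4–C3 bond leads and the O1–C2 bond follows without bond rotation (concerted, asynchronous, suprafacial on the dienophile). The closest known reaction types are the chiral phosphoric acid and N-triflylphosphoramide catalysed [4+2] cycloadditions of in situ ortho-quinone methides with styrenes and the hetero-Diels–Alder reactions of phloroglucinol-derived ortho-quinone methides with alkenes; an alkenylboronate as the 2π partner and an unsubstituted methide carbon in the asymmetric version are new. The pyran ring of the fourth flavan unit is closed in this [4+2] (hetero-Diels–Alder) mode, forming C4–C3 and O1–C2 in one event, and the C–B bond of 26 is then oxidised with retention to the C3 hydroxyl. The 2,3-cis relationship follows stereospecifically from the Z geometry of 24, and the absolute sense at C2 and C3 (2R,3R) is set by the chiral counter-anion bound at the quinone methide oxygen, the remote stereocentres of the trimer having no say. The step needs the aryl group at C2, which is secured because the 3,4-bis(benzyloxy)phenyl group and the β-C–B bond stabilise positive charge at C2 and make the boron-bearing carbon the nucleophilic terminus, and it needs closure through the right oxygen and carbon, which is secured because only the oxygen para to the interflavan carbon is free while the two flanking oxygens are benzyl ethers and the methylene sits on one of two equivalent ortho carbons. Slow addition of 21 to an excess of 24 should keep 25 from alkylating the benzyloxyarenes of a second molecule.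

Step 18
Reactants: 27 the octadeca-O-benzyl tetramer
Product: 28 epicatechin-(4β→6)-epiafzelechin-(4β→8)-epicatechin-(4β→6)-epicatechin (CNP0103636.1)
Conditions: H2 (1 atm), Pd(OH)2/C, THF/MeOH/H2O, rt
Reagents that add atoms: none
Why: neutral hydrogenolysis cleaves all eighteen benzyl ethers (aryl and secondary alkyl) without touching the interflavan C–C bonds, the pyran C–O bonds or any stereocentre.

**Compound list**

1 | (−)-epicatechin | O[C@@H]1Cc2c(O)cc(O)cc2O[C@@H]1c1ccc(O)c(O)c1 | starting material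
2 | 5,7,3',4'-tetra-O-benzyl-(−)-epicatechin | O[C@@H]1Cc2c(OCc6ccccc6)cc(OCc6ccccc6)cc2O[C@@H]1c1ccc(OCc6ccccc6)c(OCc6ccccc6)c1 | intermediate
3 | 4β-(2-ethoxyethoxy)-5,7,3',4'-tetra-O-benzylepicatechin | CCOCCO[C@H]1c2c(OCc6ccccc6)cc(OCc6ccccc6)cc2O[C@H](c2ccc(OCc6ccccc6)c(OCc6ccccc6)c2)[C@@H]1O | intermediate
4 | 3,5,7,3',4'-penta-O-benzyl-4β-(2-ethoxyethoxy)epicatechin | CCOCCO[C@H]1c2c(OCc6ccccc6)cc(OCc6ccccc6)cc2O[C@H](c2ccc(OCc6ccccc6)c(OCc6ccccc6)c2)[C@@H]1OCc6ccccc6 | intermediate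
5 | 3,5-bis(benzyloxy)phenol | Oc1cc(OCc2ccccc2)cc(OCc2ccccc2)c1 | starting material
6 | [3,5-bis(benzyloxy)phenoxy]triisopropylsilane | CC(C)[Si](C(C)C)(C(C)C)Oc1cc(OCc2ccccc2)cc(OCc2ccccc2)c1 | intermediate
7 | 3,5,7,3',4'-penta-O-benzyl-4β-[2,6-bis(benzyloxy)-4-(triisopropylsilyloxy)phenyl]epicatechin | CC(C)[Si](C(C)C)(C(C)C)Oc1cc(OCc6ccccc6)c([C@H]2c3c(OCc6ccccc6)cc(OCc6ccccc6)cc3O[C@H](c3ccc(OCc6ccccc6)c(OCc6ccccc6)c3)[C@@H]2OCc6ccccc6)c(OCc6ccccc6)c1 | intermediate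
8 | 3,5,7,3',4'-penta-O-benzyl-4β-[2,6-bis(benzyloxy)-4-hydroxyphenyl]epicatechin | Oc1cc(OCc6ccccc6)c([C@H]2c3c(OCc6ccccc6)cc(OCc6ccccc6)cc3O[C@H](c3ccc(OCc6ccccc6)c(OCc6ccccc6)c3)[C@@H]2OCc6ccccc6)c(OCc6ccccc6)c1 | intermediate
9 | 3,5,7,3',4'-penta-O-benzyl-4β-[2,6-bis(benzyloxy)-3-formyl-4-hydroxyphenyl]epicatechin | O=Cc1c(O)cc(OCc6ccccc6)c([C@H]2c3c(OCc6ccccc6)cc(OCc6ccccc6)cc3O[C@H](c3ccc(OCc6ccccc6)c(OCc6ccccc6)c3)[C@@H]2OCc6ccccc6)c1OCc6ccccc6 | intermediate
10 | 3,5,7,3',4'-penta-O-benzyl-4β-[2,6-bis(benzyloxy)-4-hydroxy-3-(hydroxymethyl)phenyl]epicatechin | OCc1c(O)cc(OCc6ccccc6)c([C@H]2c3c(OCc6ccccc6)cc(OCc6ccccc6)cc3O[C@H](c3ccc(OCc6ccccc6)c(OCc6ccccc6)c3)[C@@H]2OCc6ccccc6)c1OCc6ccccc6 | intermediate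
11 | 1-(benzyloxy)-4-ethynylbenzene | C#Cc1ccc(OCc2ccccc2)cc1 | starting material
12 | 2-[(Z)-2-(4-benzyloxyphenyl)ethenyl]-4,4,5,5-tetramethyl-1,3,2-dioxaborolane | CC1(C)OB(/C=C\c2ccc(OCc3ccccc3)cc2)OC1(C)C | intermediate
13 | 3,5-bis(benzyloxy)-6-methylidene-4-(penta-O-benzylepicatechin-4β-yl)cyclohexa-2,4-dien-1-one | C=C1C(=O)C=C(OCc6ccccc6)C([C@H]2c3c(OCc6ccccc6)cc(OCc6ccccc6)cc3O[C@H](c3ccc(OCc6ccccc6)c(OCc6ccccc6)c3)[C@@H]2OCc6ccccc6)=C1OCc6ccccc6 | intermediate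
14 | penta-O-benzylepicatechin-(4β→6)-[5,7,4'-tri-O-benzyl-3-deoxy-3-(pinacolatoboryl)epiafzelechin], boron cis to the 2-aryl group | O(Cc6ccccc6)c1ccc([C@H]2Oc3cc(OCc6ccccc6)c([C@H]4c5c(OCc6ccccc6)cc(OCc6ccccc6)cc5O[C@H](c5ccc(OCc6ccccc6)c(OCc6ccccc6)c5)[C@@H]4OCc6ccccc6)c(OCc6ccccc6)c3C[C@H]2B7OC(C)(C)C(C)(C)O7)cc1 | intermediate
15 | 3,5,7,3',4'-penta-O-benzylepicatechin-(4β→6)-5,7,4'-tri-O-benzylepiafzelechin | O(Cc6ccccc6)c1ccc([C@H]2Oc3cc(OCc6ccccc6)c([C@H]4c5c(OCc6ccccc6)cc(OCc6ccccc6)cc5O[C@H](c5ccc(OCc6ccccc6)c(OCc6ccccc6)c5)[C@@H]4OCc6ccccc6)c(OCc6ccccc6)c3C[C@H]2O)cc1 | intermediate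
16 | penta-O-benzylepicatechin-(4β→6)-[5,7,4'-tri-O-benzyl-4β-(2-ethoxyethoxy)epiafzelechin] | O(Cc6ccccc6)c1ccc([C@H]2Oc3cc(OCc6ccccc6)c([C@H]4c5c(OCc6ccccc6)cc(OCc6ccccc6)cc5O[C@H](c5ccc(OCc6ccccc6)c(OCc6ccccc6)c5)[C@@H]4OCc6ccccc6)c(OCc6ccccc6)c3[C@H](OCCOCC)[C@H]2O)cc1 | intermediate
17 | penta-O-benzylepicatechin-(4β→6)-[3,5,7,4'-tetra-O-benzyl-4β-(2-ethoxyethoxy)epiafzelechin] | O(Cc6ccccc6)c1ccc([C@H]2Oc3cc(OCc6ccccc6)c([C@H]4c5c(OCc6ccccc6)cc(OCc6ccccc6)cc5O[C@H](c5ccc(OCc6ccccc6)c(OCc6ccccc6)c5)[C@@H]4OCc6ccccc6)c(OCc6ccccc6)c3[C@H](OCCOCC)[C@H]2OCc6ccccc6)cc1 | intermediate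
18 | penta-O-benzylepicatechin-(4β→6)-tetra-O-benzylepiafzelechin-(4β→8)-{penta-O-benzyl-4β-[2,6-bis(benzyloxy)-4-(triisopropylsilyloxy)phenyl]epicatechin} | O(Cc6ccccc6)c1ccc([C@H]2Oc3cc(OCc6ccccc6)c([C@H]4c5c(OCc6ccccc6)cc(OCc6ccccc6)cc5O[C@H](c5ccc(OCc6ccccc6)c(OCc6ccccc6)c5)[C@@H]4OCc6ccccc6)c(OCc6ccccc6)c3[C@H](c3c(OCc6ccccc6)cc(OCc6ccccc6)c4c3O[C@H](c3ccc(OCc6ccccc6)c(OCc6ccccc6)c3)[C@H](OCc6ccccc6)[C@H]4c3c(OCc6ccccc6)cc(O[Si](C(C)C)(C(C)C)C(C)C)cc3OCc6ccccc6)[C@H]2OCc6ccccc6)cc1 | intermediate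
19 | penta-O-benzylepicatechin-(4β→6)-tetra-O-benzylepiafzelechin-(4β→8)-{penta-O-benzyl-4β-[2,6-bis(benzyloxy)-4-hydroxyphenyl]epicatechin} | O(Cc6ccccc6)c1ccc([C@H]2Oc3cc(OCc6ccccc6)c([C@H]4c5c(OCc6ccccc6)cc(OCc6ccccc6)cc5O[C@H](c5ccc(OCc6ccccc6)c(OCc6ccccc6)c5)[C@@H]4OCc6ccccc6)c(OCc6ccccc6)c3[C@H](c3c(OCc6ccccc6)cc(OCc6ccccc6)c4c3O[C@H](c3ccc(OCc6ccccc6)c(OCc6ccccc6)c3)[C@H](OCc6ccccc6)[C@H]4c3c(OCc6ccccc6)cc(O)cc3OCc6ccccc6)[C@H]2OCc6ccccc6)cc1 | intermediate
20 | penta-O-benzylepicatechin-(4β→6)-tetra-O-benzylepiafzelechin-(4β→8)-{penta-O-benzyl-4β-[2,6-bis(benzyloxy)-3-formyl-4-hydroxyphenyl]epicatechin} | O(Cc6ccccc6)c1ccc([C@H]2Oc3cc(OCc6ccccc6)c([C@H]4c5c(OCc6ccccc6)cc(OCc6ccccc6)cc5O[C@H](c5ccc(OCc6ccccc6)c(OCc6ccccc6)c5)[C@@H]4OCc6ccccc6)c(OCc6ccccc6)c3[C@H](c3c(OCc6ccccc6)cc(OCc6ccccc6)c4c3O[C@H](c3ccc(OCc6ccccc6)c(OCc6ccccc6)c3)[C@H](OCc6ccccc6)[C@H]4c3c(OCc6ccccc6)cc(O)c(C=O)c3OCc6ccccc6)[C@H]2OCc6ccccc6)cc1 | intermediate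
21 | penta-O-benzylepicatechin-(4β→6)-tetra-O-benzylepiafzelechin-(4β→8)-{penta-O-benzyl-4β-[2,6-bis(benzyloxy)-4-hydroxy-3-(hydroxymethyl)phenyl]epicatechin} | O(Cc6ccccc6)c1ccc([C@H]2Oc3cc(OCc6ccccc6)c([C@H]4c5c(OCc6ccccc6)cc(OCc6ccccc6)cc5O[C@H](c5ccc(OCc6ccccc6)c(OCc6ccccc6)c5)[C@@H]4OCc6ccccc6)c(OCc6ccccc6)c3[C@H](c3c(OCc6ccccc6)cc(OCc6ccccc6)c4c3O[C@H](c3ccc(OCc6ccccc6)c(OCc6ccccc6)c3)[C@H](OCc6ccccc6)[C@H]4c3c(OCc6ccccc6)cc(O)c(CO)c3OCc6ccccc6)[C@H]2OCc6ccccc6)cc1 | intermediate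
22 | 3,4-bis(benzyloxy)benzaldehyde | O=Cc1ccc(OCc2ccccc2)c(OCc2ccccc2)c1 | starting material
23 | 1,2-bis(benzyloxy)-4-ethynylbenzene | C#Cc1ccc(OCc2ccccc2)c(OCc2ccccc2)c1 | intermediate
24 | 2-[(Z)-2-(3,4-bis(benzyloxy)phenyl)ethenyl]-4,4,5,5-tetramethyl-1,3,2-dioxaborolane | CC1(C)OB(/C=C\c2ccc(OCc3ccccc3)c(OCc3ccccc3)c2)OC1(C)C | intermediate
25 | ortho-quinone methide of 21: the pendant ring is 3,5-bis(benzyloxy)-6-methylidenecyclohexa-2,4-dien-1-one bound through its C4 to C4β of the third flavan unit | O(Cc6ccccc6)c1ccc([C@H]2Oc3cc(OCc6ccccc6)c([C@H]4c5c(OCc6ccccc6)cc(OCc6ccccc6)cc5O[C@H](c5ccc(OCc6ccccc6)c(OCc6ccccc6)c5)[C@@H]4OCc6ccccc6)c(OCc6ccccc6)c3[C@H](c3c(OCc6ccccc6)cc(OCc6ccccc6)c4c3O[C@H](c3ccc(OCc6ccccc6)c(OCc6ccccc6)c3)[C@H](OCc6ccccc6)[C@H]4C3=C(OCc6ccccc6)C(=C)C(=O)C=C3OCc6ccccc6)[C@H]2OCc6ccccc6)cc1 | intermediate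
26 | penta-O-benzylepicatechin-(4β→6)-tetra-O-benzylepiafzelechin-(4β→8)-penta-O-benzylepicatechin-(4β→6)-[5,7,3',4'-tetra-O-benzyl-3-deoxy-3-(pinacolatoboryl)epicatechin], boron cis to the 2-aryl group | O(Cc6ccccc6)c1ccc([C@H]2Oc3cc(OCc6ccccc6)c([C@H]4c5c(OCc6ccccc6)cc(OCc6ccccc6)cc5O[C@H](c5ccc(OCc6ccccc6)c(OCc6ccccc6)c5)[C@@H]4OCc6ccccc6)c(OCc6ccccc6)c3[C@H](c3c(OCc6ccccc6)cc(OCc6ccccc6)c4c3O[C@H](c3ccc(OCc6ccccc6)c(OCc6ccccc6)c3)[C@H](OCc6ccccc6)[C@H]4c3c(OCc6ccccc6)cc4c(c3OCc6ccccc6)C[C@@H](B7OC(C)(C)C(C)(C)O7)[C@@H](c3ccc(OCc6ccccc6)c(OCc6ccccc6)c3)O4)[C@H]2OCc6ccccc6)cc1 | intermediate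
27 | penta-O-benzylepicatechin-(4β→6)-tetra-O-benzylepiafzelechin-(4β→8)-penta-O-benzylepicatechin-(4β→6)-5,7,3',4'-tetra-O-benzylepicatechin | O(Cc6ccccc6)c1ccc([C@H]2Oc3cc(OCc6ccccc6)c([C@H]4c5c(OCc6ccccc6)cc(OCc6ccccc6)cc5O[C@H](c5ccc(OCc6ccccc6)c(OCc6ccccc6)c5)[C@@H]4OCc6ccccc6)c(OCc6ccccc6)c3[C@H](c3c(OCc6ccccc6)cc(OCc6ccccc6)c4c3O[C@H](c3ccc(OCc6ccccc6)c(OCc6ccccc6)c3)[C@H](OCc6ccccc6)[C@H]4c3c(OCc6ccccc6)cc4c(c3OCc6ccccc6)C[C@@H](O)[C@@H](c3ccc(OCc6ccccc6)c(OCc6ccccc6)c3)O4)[C@H]2OCc6ccccc6)cc1 | intermediate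
28 | epicatechin-(4β→6)-epiafzelechin-(4β→8)-epicatechin-(4β→6)-epicatechin (CNP0103636.1) | Oc1ccc([C@H]2Oc3cc(O)c([C@H]4c5c(O)cc(O)cc5O[C@H](c5ccc(O)c(O)c5)[C@@H]4O)c(O)c3[C@H](c3c(O)cc(O)c4c3O[C@H](c3ccc(O)c(O)c3)[C@H](O)[C@H]4c3c(O)cc4c(c3O)C[C@@H](O)[C@@H](c3ccc(O)c(O)c3)O4)[C@H]2O)cc1 | target

**Step count and risks**

Total step count: 18. Longest linear sequence: 14 steps (1, 2, 3, 5, 6, 7, 9, 10, 11, 12, 13, 14, 17, 18).

Steps most likely to fail:

1. Step 17 (Proposed new method). The cycloaddition may lose its cis stereospecificity through a stepwise ionic pathway with rotation about C2–C3, the chiral anion may discriminate the faces poorly on an unsubstituted methide, boron may be lost from a β-boryl cation, or the quinone methide may alkylate benzyloxyarenes of a second molecule. The fallback uses known chemistry with both stereocentres preset; it sets out from 19 and 22 and comes back at 27. Aldehyde 22 is treated with vinylmagnesium bromide (THF, 0 °C) to give racemic 1-[3,4-bis(benzyloxy)phenyl]prop-2-en-1-ol F1. Sharpless kinetic resolution (Ti(OiPr)4, L-(+)-DIPT, TBHP, 4 Å MS, CH2Cl2, −20 °C) converts the fast-reacting (R)-enantiomer into the erythro epoxy alcohol (S)-[3,4-bis(benzyloxy)phenyl][(2R)-oxiran-2-yl]methanol F2. Mitsunobu etherification of phenol 19 with it (PPh3, DIAD, toluene, 0 °C) inverts the benzylic carbon and gives the threo aryl ether, the (R)-[3,4-bis(benzyloxy)phenyl][(2R)-oxiran-2-yl]methyl ether of 19 F3. A 6-endo epoxy-arene Friedel–Crafts cyclisation (BF3·OEt2, CH2Cl2, −78 °C) onto either of the two equivalent carbons ortho to the ether oxygen then closes the same pyran ring through C4–C4a and gives 27.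

2. Step 9 (Proposed new method). The same processes may fail here at the dimer stage. The fallback is a chiral-pool route that sets out from 4 and comes back at 15. Purchased (−)-epiafzelechin (O[C@@H]1Cc2c(O)cc(O)cc2O[C@@H]1c1ccc(O)cc1) is benzylated (BnBr, K2CO3, DMF) to 5,7,4'-tri-O-benzyl-(−)-epiafzelechin F4. This is brominated at its more reactive C8 (NBS, CH2Cl2, −40 °C) to 8-bromo-5,7,4'-tri-O-benzylepiafzelechin F5. The bromide, in excess, is coupled with 4 (TMSOTf, CH2Cl2, −78 °C) at C6, its only free A-ring carbon, to give penta-O-benzylepicatechin-(4β→6)-(8-bromo-5,7,4'-tri-O-benzylepiafzelechin) F6. Bromine–lithium exchange (n-BuLi, THF, −78 °C) and protonation with methanol then return 15.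

3. Step 5. The flavan-4-yl cation may substitute ortho to the silyloxy group instead of para, which would carry the wrong connectivity into both annulations. The fallback removes the regiochemical question; it sets out from 4 and comes back at 7. Condensation of 4 with an excess of phloroglucinol (TMSOTf, THF/CH2Cl2, −40 °C), whose three carbons are equivalent, gives 3,5,7,3',4'-penta-O-benzyl-4β-(2,4,6-trihydroxyphenyl)epicatechin F7. The unhindered para hydroxyl is silylated selectively (TIPSCl, 1 equiv, imidazole, DMF, 0 °C) to 3,5,7,3',4'-penta-O-benzyl-4β-[2,6-dihydroxy-4-(triisopropylsilyloxy)phenyl]epicatechin F8. The two hindered ortho hydroxyls are then benzylated (BnBr, K2CO3, acetone, reflux) to give 7.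

**Further compounds**

F1 | step 17 | rac-1-[3,4-bis(benzyloxy)phenyl]prop-2-en-1-ol | OC(C=C)c1ccc(OCc2ccccc2)c(OCc2ccccc2)c1
F2 | step 17 | (S)-[3,4-bis(benzyloxy)phenyl][(2R)-oxiran-2-yl]methanol | O[C@@H](c1ccc(OCc2ccccc2)c(OCc2ccccc2)c1)[C@H]1CO1
F3 | step 17 | (R)-[3,4-bis(benzyloxy)phenyl][(2R)-oxiran-2-yl]methyl ether of phenol 19 | O(Cc6ccccc6)c1ccc([C@H]2Oc3cc(OCc6ccccc6)c([C@H]4c5c(OCc6ccccc6)cc(OCc6ccccc6)cc5O[C@H](c5ccc(OCc6ccccc6)c(OCc6ccccc6)c5)[C@@H]4OCc6ccccc6)c(OCc6ccccc6)c3[C@H](c3c(OCc6ccccc6)cc(OCc6ccccc6)c4c3O[C@H](c3ccc(OCc6ccccc6)c(OCc6ccccc6)c3)[C@H](OCc6ccccc6)[C@H]4c3c(OCc6ccccc6)cc(O[C@H](c4ccc(OCc6ccccc6)c(OCc6ccccc6)c4)[C@H]5CO5)cc3OCc6ccccc6)[C@H]2OCc6ccccc6)cc1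
F4 | step 9 | 5,7,4'-tri-O-benzyl-(−)-epiafzelechin | O[C@@H]1Cc2c(OCc6ccccc6)cc(OCc6ccccc6)cc2O[C@@H]1c1ccc(OCc6ccccc6)cc1
F5 | step 9 | 8-bromo-5,7,4'-tri-O-benzyl-(−)-epiafzelechin | O[C@@H]1Cc2c(OCc6ccccc6)cc(OCc6ccccc6)c(Br)c2O[C@@H]1c1ccc(OCc6ccccc6)cc1
F6 | step 9 | penta-O-benzylepicatechin-(4β→6)-(8-bromo-5,7,4'-tri-O-benzylepiafzelechin) | O(Cc6ccccc6)c1ccc([C@H]2Oc3c(Br)c(OCc6ccccc6)c([C@H]4c5c(OCc6ccccc6)cc(OCc6ccccc6)cc5O[C@H](c5ccc(OCc6ccccc6)c(OCc6ccccc6)c5)[C@@H]4OCc6ccccc6)c(OCc6ccccc6)c3C[C@H]2O)cc1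
F7 | step 5 | 3,5,7,3',4'-penta-O-benzyl-4β-(2,4,6-trihydroxyphenyl)epicatechin | Oc1cc(O)c([C@H]2c3c(OCc6ccccc6)cc(OCc6ccccc6)cc3O[C@H](c3ccc(OCc6ccccc6)c(OCc6ccccc6)c3)[C@@H]2OCc6ccccc6)c(O)c1
F8 | step 5 | 3,5,7,3',4'-penta-O-benzyl-4β-[2,6-dihydroxy-4-(triisopropylsilyloxy)phenyl]epicatechin | CC(C)[Si](C(C)C)(C(C)C)Oc1cc(O)c([C@H]2c3c(OCc6ccccc6)cc(OCc6ccccc6)cc3O[C@H](c3ccc(OCc6ccccc6)c(OCc6ccccc6)c3)[C@@H]2OCc6ccccc6)c(O)c1
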